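**Strategy.** The pyran ring (ring C) is disconnected at O1–C8a, C4–C4a and O1–C2. In ring A, O1 and C4 occupy the adjacent carbons C8a and C4a, and the C5 oxygen flanks C4a: this is the pattern a 3,5-dialkoxybenzyne delivers when a carbonyl group adds oxygen-first at the aryne carbon remote from the neighbouring alkoxy group. A fluoride-triggered union of 3,5-bis(benzyloxy)-2-(trimethylsilyl)phenyl triflate with (E)-3,4-bis(benzyloxy)cinnamaldehyde should therefore build the complete flav-3-ene in one operation, through a benzoxete that opens and recloses by oxa-6π cyclisation. Because C2 emerges racemic, its configuration is reset at the C2-labile flavan-3-one by reduction under dynamic kinetic resolution; acylation and global debenzylation finish the route.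

Key step: step 5

Assumption: the sense of induction in step 8 is assigned by analogy with α-aryl cycloalkanones (the carbon bearing the aryl group taking the place of the aryl group of an aryl ketone), so the (R,R)-TsDPEN catalyst is expected to give the (3R) alcohol; should a trial run show the opposite sense, the (S,S) ligand would be used with no other change. Racemates with two stereocentres are drawn as one enantiomer and marked rac.

Step 1
Reactants: 1 3,5-bis(benzyloxy)phenol
Product: 2 3,5-bis(benzyloxy)phenyl N-isopropylcarbamate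
Conditions: i-PrNCO, Et3N (cat.), CH2Cl2, rt
Reagents that add atoms: isopropyl isocyanate, CC(C)N=C=O
Why: Base-catalysed addition of the phenol O–H to the isocyanate (carbamoylation) is clean for electron-rich phenols, and the N–H carbamate is chosen because it directs ortho-metalation yet is later removed under mild amine conditions.

Step 2
Reactants: 2 3,5-bis(benzyloxy)phenyl N-isopropylcarbamate
Product: 6 3,5-bis(benzyloxy)-2-(trimethylsilyl)phenyl N-isopropylcarbamate, via N-silyl carbamate 3 (not isolated), via aryllithium 4 (not isolated), via bis-silyl carbamate 5 (not isolated)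
Conditions: TMSOTf, TMEDA, Et2O, 0 °C to rt; n-BuLi, TMEDA, −78 °C; TMSCl, −78 °C to rt; aq. NaHSO4
Reagents that add atoms: chlorotrimethylsilane (TMSCl), C[Si](C)(C)Cl
Why: Directed ortho-metalation of the in situ N-silylated carbamate should occur at C2, flanked by the carbamate and a benzyloxy group (both ortho positions are equivalent by symmetry), and silyl trapping at −78 °C should outrun benzylic deprotonation and anionic Fries migration, the N-silyl group falling off on acidic work-up.

Step 3
Reactants: 6 3,5-bis(benzyloxy)-2-(trimethylsilyl)phenyl N-isopropylcarbamate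
Product: 8 3,5-bis(benzyloxy)-2-(trimethylsilyl)phenyl trifluoromethanesulfonate, via silyl phenol 7 (not isolated)
Conditions: DBU, Et2NH, MeCN, 40 °C; then PhNTf2, rt
Reagents that add atoms: N-phenylbis(trifluoromethanesulfonimide) (PhNTf2), O=S(=O)(N(c1ccccc1)S(=O)(=O)C(F)(F)F)C(F)(F)F
Why: DBU removes the carbamate N–H and E1cB loss of the carbamoyl unit (scavenged by Et2NH as a urea) frees the phenoxide of 7, which is O-triflated in the same pot, so the desilylation-prone silyl phenol is never isolated.

Step 4
Reactants: 9 3,4-bis(benzyloxy)benzaldehyde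
Product: 10 (E)-3-[3,4-bis(benzyloxy)phenyl]prop-2-enal
Conditions: Ph3P=CHCHO (limiting), toluene, 90 °C
Reagents that add atoms: (triphenylphosphoranylidene)acetaldehyde, O=CC=P(c1ccccc1)(c1ccccc1)c1ccccc1
Why: Wittig olefination with the formyl-stabilised ylide gives the E-enal in one step, and keeping the ylide limiting should hold a second homologation of the product to a minimum.

Step 5
Reactants: 8 3,5-bis(benzyloxy)-2-(trimethylsilyl)phenyl trifluoromethanesulfonate; 10 (E)-3-[3,4-bis(benzyloxy)phenyl]prop-2-enal
Product: 14 racemic 5,7-bis(benzyloxy)-2-[3,4-bis(benzyloxy)phenyl]-2H-chromene, via aryne 11 (not isolated), via benzoxete 12 (not isolated), via ortho-quinone methide 13 (not isolated)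
Conditions: CsF, MeCN/toluene (1:1), 25 °C, slow addition of 8
Reagents that add atoms: none
Why: Fluoride attacks silicon in 8 and triflate departs to give aryne 11, which adds the aldehyde C=O of 10 in a polar, stepwise [2+2] fashion: the carbonyl oxygen bonds to the aryne carbon that becomes C8a while the developing aryl anion at C4a, stabilised inductively by the adjacent C5 benzyloxy group, closes onto the carbonyl carbon to give benzoxete 12. Strain then drives electrocyclic opening of the four-membered ring to ortho-quinone methide 13, and ring C is closed by a thermal disrotatory oxa-6π electrocyclisation that forms O1–C2 and restores the aromaticity of ring A. The closest known reaction type is the annulation of arynes from ortho-silylaryl triflates with α,β-unsaturated aldehydes to give 2H-chromenes. The single new stereocentre, C2, has no controlling element and is accepted as racemic because step 8 resets it. The step needs regioselective aryne addition, which the C5 alkoxy group secures by distorting the aryne so that the nucleophilic oxygen adds at the distal carbon, and it needs cyclisation of 13 to beat intermolecular trapping, which the conjugated E-styryl arm secures by making the closure intramolecular.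

Step 6
Reactants: 14 racemic 5,7-bis(benzyloxy)-2-[3,4-bis(benzyloxy)phenyl]-2H-chromene
Product: 16 rac-(2R,3S)-5,7-bis(benzyloxy)-2-[3,4-bis(benzyloxy)phenyl]chroman-3-ol (2,3-trans), via C3 alkylborane 15 (not isolated)
Conditions: BH3·THF, THF, 0 °C to rt; then NaOH, H2O2, H2O, 0 °C to rt
Reagents that add atoms: hydrogen peroxide, OO
Why: Hydroboration–oxidation should place boron at C3 (styrene-type polarisation by ring A, reinforced by the electron-withdrawing allylic O1) on the face opposite the C2 aryl group, and oxidation with retention then gives the 2,3-trans alcohol, C3 being set relative to C2 by substrate control.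

Step 7
Reactants: 16 rac-(2R,3S)-5,7-bis(benzyloxy)-2-[3,4-bis(benzyloxy)phenyl]chroman-3-ol
Product: 17 racemic 5,7-bis(benzyloxy)-2-[3,4-bis(benzyloxy)phenyl]chroman-3-one
Conditions: Dess–Martin periodinane, CH2Cl2, rt
Reagents that add atoms: none
Why: Dess–Martin oxidation of the secondary alcohol runs under near-neutral conditions that spare the benzyl ethers and the electron-rich rings, and it deliberately erases C3 so that both centres can be set together in the next step.

Step 8
Reactants: 17 racemic 5,7-bis(benzyloxy)-2-[3,4-bis(benzyloxy)phenyl]chroman-3-one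
Product: 19 (2R,3R)-5,7-bis(benzyloxy)-2-[3,4-bis(benzyloxy)phenyl]chroman-3-ol (2,3-cis), via enol 18 (not isolated)
Conditions: RuCl(p-cymene)[(R,R)-TsDPEN] (cat.), HCO2H/Et3N (1:1), CH2Cl2, 30 °C
Reagents that add atoms: none
Why: In this Noyori–Ikariya asymmetric transfer hydrogenation under dynamic kinetic resolution, the C2 hydrogen (α to the ketone, benzylic and α to O1) should exchange through enol 18 under the amine base faster than reduction, while the chiral ruthenium hydride selects the C3 face (3R) and, by equatorial hydride delivery next to the pseudo-equatorial C2 aryl group, consumes the (2R)-ketone preferentially to give the axial, cis (2R,3R) alcohol.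

Step 9
Reactants: 19 (2R,3R)-5,7-bis(benzyloxy)-2-[3,4-bis(benzyloxy)phenyl]chroman-3-ol; 20 4-(benzyloxy)benzoic acid
Product: 22 (2R,3R)-5,7-bis(benzyloxy)-2-[3,4-bis(benzyloxy)phenyl]chroman-3-yl 4-(benzyloxy)benzoate, via O-acylisourea 21 (not isolated)
Conditions: DCC, DMAP (cat.), CH2Cl2, 0 °C to rt
Reagents that add atoms: none
Why: Steglich esterification acylates the hindered axial C3 hydroxyl through DMAP acyl transfer without breaking the C3–O bond, so the (2R,3R) configuration is retained.

Step 10
Reactants: 22 (2R,3R)-5,7-bis(benzyloxy)-2-[3,4-bis(benzyloxy)phenyl]chroman-3-yl 4-(benzyloxy)benzoate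
Product: 23 epicatechin 3-O-p-hydroxybenzoate, (2R,3R)-2-(3,4-dihydroxyphenyl)-5,7-dihydroxychroman-3-yl 4-hydroxybenzoate
Conditions: H2 (1 atm), Pd(OH)2/C, THF/MeOH, rt
Reagents that add atoms: none
Why: Catalytic hydrogenolysis of the five aryl benzyl ethers at atmospheric pressure should be much faster than cleavage of the cyclic C2–O1 benzylic ether or any attack on the ester, so both stereocentres and the benzoate survive.

**Compound list**

1 | 3,5-bis(benzyloxy)phenol | Oc1cc(OCc2ccccc2)cc(OCc2ccccc2)c1 | starting material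
2 | 3,5-bis(benzyloxy)phenyl N-isopropylcarbamate | CC(C)NC(=O)Oc1cc(OCc2ccccc2)cc(OCc2ccccc2)c1 | intermediate
3 | 3,5-bis(benzyloxy)phenyl N-isopropyl-N-(trimethylsilyl)carbamate (in situ) | CC(C)N(C(=O)Oc1cc(OCc2ccccc2)cc(OCc2ccccc2)c1)[Si](C)(C)C | intermediate
4 | 2-lithio derivative of 3 (in situ) | CC(C)N(C(=O)Oc1cc(OCc2ccccc2)cc(OCc2ccccc2)c1[Li])[Si](C)(C)C | intermediate
5 | 3,5-bis(benzyloxy)-2-(trimethylsilyl)phenyl N-isopropyl-N-(trimethylsilyl)carbamate (in situ) | CC(C)N(C(=O)Oc1cc(OCc2ccccc2)cc(OCc2ccccc2)c1[Si](C)(C)C)[Si](C)(C)C | intermediate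
6 | 3,5-bis(benzyloxy)-2-(trimethylsilyl)phenyl N-isopropylcarbamate | CC(C)NC(=O)Oc1cc(OCc2ccccc2)cc(OCc2ccccc2)c1[Si](C)(C)C | intermediate
7 | 3,5-bis(benzyloxy)-2-(trimethylsilyl)phenol (in situ, as its DBU salt) | Oc1cc(OCc2ccccc2)cc(OCc2ccccc2)c1[Si](C)(C)C | intermediate
8 | 3,5-bis(benzyloxy)-2-(trimethylsilyl)phenyl trifluoromethanesulfonate | C[Si](C)(C)c1c(OS(=O)(=O)C(F)(F)F)cc(OCc2ccccc2)cc1OCc1ccccc1 | intermediate
9 | 3,4-bis(benzyloxy)benzaldehyde | O=Cc1ccc(OCc2ccccc2)c(OCc2ccccc2)c1 | starting material
10 | (E)-3-[3,4-bis(benzyloxy)phenyl]prop-2-enal | O=C/C=C/c1ccc(OCc2ccccc2)c(OCc2ccccc2)c1 | intermediate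
11 | 3,5-bis(benzyloxy)benzyne (in situ) | C1#CC(OCc2ccccc2)=CC(OCc2ccccc2)=C1 | intermediate
12 | 3,5-bis(benzyloxy)-2-[(E)-2-(3,4-bis(benzyloxy)phenyl)ethenyl]-2H-benzo[b]oxete (in situ, racemic) | O1C(/C=C/c2ccc(OCc3ccccc3)c(OCc3ccccc3)c2)c2c(OCc3ccccc3)cc(OCc3ccccc3)cc12 | intermediate
13 | 3,5-bis(benzyloxy)-6-[(E)-3-(3,4-bis(benzyloxy)phenyl)prop-2-en-1-ylidene]cyclohexa-2,4-dien-1-one (in situ) | O=C1C=C(OCc2ccccc2)C=C(OCc2ccccc2)C1=C/C=C/c1ccc(OCc2ccccc2)c(OCc2ccccc2)c1 | intermediate
14 | racemic 5,7-bis(benzyloxy)-2-[3,4-bis(benzyloxy)phenyl]-2H-chromene | C1=CC(c2ccc(OCc3ccccc3)c(OCc3ccccc3)c2)Oc2cc(OCc3ccccc3)cc(OCc3ccccc3)c21 | intermediate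
15 | rac-trans-[5,7-bis(benzyloxy)-2-(3,4-bis(benzyloxy)phenyl)chroman-3-yl]borane (in situ, written as the monoalkylborane) | B[C@H]1Cc2c(OCc3ccccc3)cc(OCc3ccccc3)cc2O[C@@H]1c1ccc(OCc2ccccc2)c(OCc2ccccc2)c1 | intermediate
16 | rac-(2R,3S)-5,7-bis(benzyloxy)-2-[3,4-bis(benzyloxy)phenyl]chroman-3-ol (2,3-trans) | O[C@H]1Cc2c(OCc3ccccc3)cc(OCc3ccccc3)cc2O[C@@H]1c1ccc(OCc2ccccc2)c(OCc2ccccc2)c1 | intermediate
17 | racemic 5,7-bis(benzyloxy)-2-[3,4-bis(benzyloxy)phenyl]chroman-3-one | O=C1Cc2c(OCc3ccccc3)cc(OCc3ccccc3)cc2OC1c1ccc(OCc2ccccc2)c(OCc2ccccc2)c1 | intermediate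
18 | 5,7-bis(benzyloxy)-2-[3,4-bis(benzyloxy)phenyl]-4H-chromen-3-ol (in situ, achiral enol) | OC1=C(c2ccc(OCc3ccccc3)c(OCc3ccccc3)c2)Oc2cc(OCc3ccccc3)cc(OCc3ccccc3)c2C1 | intermediate
19 | (2R,3R)-5,7-bis(benzyloxy)-2-[3,4-bis(benzyloxy)phenyl]chroman-3-ol (2,3-cis) | O[C@@H]1Cc2c(OCc3ccccc3)cc(OCc3ccccc3)cc2O[C@@H]1c1ccc(OCc2ccccc2)c(OCc2ccccc2)c1 | intermediate
20 | 4-(benzyloxy)benzoic acid | O=C(O)c1ccc(OCc2ccccc2)cc1 | starting material
21 | O-[4-(benzyloxy)benzoyl]-N,N'-dicyclohexylisourea (in situ) | O=C(OC(=NC1CCCCC1)NC1CCCCC1)c1ccc(OCc2ccccc2)cc1 | intermediate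
22 | (2R,3R)-5,7-bis(benzyloxy)-2-[3,4-bis(benzyloxy)phenyl]chroman-3-yl 4-(benzyloxy)benzoate | O=C(O[C@@H]1Cc2c(OCc3ccccc3)cc(OCc3ccccc3)cc2O[C@@H]1c1ccc(OCc2ccccc2)c(OCc2ccccc2)c1)c1ccc(OCc2ccccc2)cc1 | intermediate
23 | epicatechin 3-O-p-hydroxybenzoate, (2R,3R) | O=C(O[C@@H]1Cc2c(O)cc(O)cc2O[C@@H]1c1ccc(O)c(O)c1)c1ccc(O)cc1 | target

**Step count.** Total: 10 steps. Longest linear sequence: 9 steps (from 1 through steps 1, 2, 3, 5, 6, 7, 8, 9 and 10); step 4 is a one-step side branch.

**Steps most likely to fail**

Step 5. The aryne, the quinone methide or the chromene product may be intercepted by a second aryne, by the enal or by fluoride before or after the oxa-6π closure, and the electron-rich flav-3-ene may decompose on acidic silica. The fallback sets out from 1 and 10 and comes back at 14. The two are heated with PhB(OH)2 and catalytic propionic acid in toluene with azeotropic removal of water. The boron tether enforces attack of the aldehyde at the ortho carbon of the phenol and gives the 2-phenyl-1,3,2-benzodioxaborinine F1. This fragments thermally to the same quinone methide 13, which closes to 14. This is the known phenylboronic acid-mediated condensation of phenols with enals. It would replace steps 1 to 3 and 5.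

Step 8. Epimerisation at C2 may be too slow relative to hydride transfer, or facial discrimination at C3 may be weak, eroding enantiomeric or cis/trans purity. The fallback sets out from 17 and comes back at 19. Reduction with LiBH(s-Bu)3 in THF at −78 °C, by equatorial hydride delivery, should give the racemic cis alcohol F2. Its enantiomers are then separated by preparative chromatography on a chiral stationary phase into 19 and the (2S,3S) antipode F3. Stereocontrol thus rests on a diastereoselective reduction plus resolution instead of asymmetric catalysis.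

Step 2. Benzylic deprotonation of the ether groups followed by 1,2-Wittig rearrangement, or carbamoyl migration before silylation, may compete with ortho-lithiation. The fallback sets out from 1 and comes back at 8, replacing steps 1 to 3. Amine-directed ortho-bromination (NBS, catalytic i-Pr2NH, CH2Cl2, 0 °C) should give 3,5-bis(benzyloxy)-2-bromophenol F4. O-silylation with (Me3Si)2NH in THF gives the aryl trimethylsilyl ether F5. Treatment with n-BuLi in THF at −78 °C effects bromine–lithium exchange, much faster than benzylic deprotonation, to the aryllithium F6. F6 undergoes a 1,3 O-to-C silyl shift (retro-Brook) to the lithium salt of 7, which is trapped with Tf2O to give 8.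

**Further compounds**

F1 | step 5 | 5,7-bis(benzyloxy)-4-[(E)-2-(3,4-bis(benzyloxy)phenyl)ethenyl]-2-phenyl-4H-benzo[d][1,3,2]dioxaborinine (racemic) | c1ccccc1B1Oc2cc(OCc3ccccc3)cc(OCc3ccccc3)c2C(/C=C/c2ccc(OCc3ccccc3)c(OCc3ccccc3)c2)O1
F2 | step 8 | rac-(2R,3R)-5,7-bis(benzyloxy)-2-[3,4-bis(benzyloxy)phenyl]chroman-3-ol (racemic cis alcohol, one enantiomer drawn) | O[C@@H]1Cc2c(OCc3ccccc3)cc(OCc3ccccc3)cc2O[C@@H]1c1ccc(OCc2ccccc2)c(OCc2ccccc2)c1
F3 | step 8 | (2S,3S)-5,7-bis(benzyloxy)-2-[3,4-bis(benzyloxy)phenyl]chroman-3-ol | O[C@H]1Cc2c(OCc3ccccc3)cc(OCc3ccccc3)cc2O[C@H]1c1ccc(OCc2ccccc2)c(OCc2ccccc2)c1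
F4 | step 2 | 3,5-bis(benzyloxy)-2-bromophenol | Oc1cc(OCc2ccccc2)cc(OCc2ccccc2)c1Br
F5 | step 2 | [3,5-bis(benzyloxy)-2-bromophenoxy]trimethylsilane | C[Si](C)(C)Oc1cc(OCc2ccccc2)cc(OCc2ccccc2)c1Br
F6 | step 2 | [2,4-bis(benzyloxy)-6-(trimethylsilyloxy)phenyl]lithium | C[Si](C)(C)Oc1cc(OCc2ccccc2)cc(OCc2ccccc2)c1[Li]
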